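**Retrosynthetic overview**

1. Feature: the only ring is the butenolide O1–C2(=O)–C3=C4–C5. Its single stereocentre C5 is a secondary carbinol carbon that carries a benzyl group and is bonded to alkenyl C4, the pattern left when an alkenyl group migrates from boron onto a chiral carbenoid carbon and the C–B bond is then oxidised.
2. The ring is closed last (step 8): O1–C2 by acid lactonisation of a Z-γ-hydroxy tert-butyl enoate. C5–O1 comes from C5–B by oxidation with retention (step 7).
3. C4–C5 (step 6): 1,2-metallate rearrangement of the boronate complex from (+)-sparteine-ligated lithiated 2-phenylethyl carbamate and a tetrasubstituted alkenyl pinacol boronate with boron cis to the ester.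
4. C4–B: Miyaura borylation of the Z-enol triflate of a 2-benzyl β-keto ester, built from phenylacetyl chloride, Meldrum's acid, tert-butanol and benzyl bromide.

Key step: step 6

Remark on the chemistry: s-BuLi/(−)-sparteine removes the pro-S hydrogen of primary O-alkyl carbamates, so (+)-sparteine (taken as purchasable; the (+)-sparteine surrogate would serve equally) is used to reach S at C5.

**Route**

Step 1
Reactants: 1 2-phenylethanol
Product: 2 2-phenylethyl N,N-diisopropylcarbamate
Conditions: iPr2NCOCl, Et3N, CH2Cl2, reflux
Reagents that add atoms: N,N-diisopropylcarbamoyl chloride, CC(C)N(C(C)C)C(=O)Cl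
Why: O-carbamoylation of a primary alcohol by acyl substitution at a carbamoyl chloride is routine and installs the group that later directs the lithiation and serves as the leaving group.

Step 2
Reactants: 3 phenylacetyl chloride; 4 Meldrum's acid
Product: 6 tert-butyl 3-oxo-4-phenylbutanoate, via phenylacetyl Meldrum's acid 5 (not isolated)
Conditions: pyridine, CH2Cl2, 0 °C → rt; aq. HCl wash, concentrate; then t-BuOH, toluene, 80 °C
Reagents that add atoms: tert-butanol, CC(C)(C)O
Why: C-acylation of Meldrum's acid followed by alcoholysis with loss of acetone and CO2 (Oikawa–Yonemitsu β-keto ester synthesis) is a standard way from an acid chloride to a β-keto ester and tolerates the enolisable phenylacetyl unit.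

Step 3
Reactants: 6 tert-butyl 3-oxo-4-phenylbutanoate; 7 benzyl bromide
Product: 8 tert-butyl 2-benzyl-3-oxo-4-phenylbutanoate (racemic)
Conditions: K2CO3, acetone, reflux
Reagents that add atoms: none
Why: The C2–H between the two carbonyl groups is by far the most acidic site, so carbonate-mediated enolate C-alkylation (acetoacetic ester alkylation) with the reactive benzylic bromide should place the benzyl group at C2; the racemic stereocentre is removed in step 4.

Step 4
Reactants: 8 tert-butyl 2-benzyl-3-oxo-4-phenylbutanoate
Product: 9 tert-butyl (Z)-2-benzyl-4-phenyl-3-{[(trifluoromethyl)sulfonyl]oxy}but-2-enoate (OTf cis to the ester)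
Conditions: NaH, CH2Cl2, 0 °C; then Tf2O, 0 °C
Reagents that add atoms: trifluoromethanesulfonic anhydride, O=S(=O)(OS(=O)(=O)C(F)(F)F)C(F)(F)F
Why: In a non-coordinating solvent the sodium cation bridges the enolate oxygen and the ester carbonyl, so O-sulfonylation of this chelated enolate (enol triflate formation) should give the isomer with OTf cis to the ester.

Step 5
Reactants: 9 tert-butyl (Z)-2-benzyl-4-phenyl-3-{[(trifluoromethyl)sulfonyl]oxy}but-2-enoate
Product: 10 tert-butyl (E)-2-benzyl-4-phenyl-3-(4,4,5,5-tetramethyl-1,3,2-dioxaborolan-2-yl)but-2-enoate (boron cis to the ester)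
Conditions: B2pin2, PdCl2(PPh3)2 (cat.), PPh3, K2CO3, dioxane, 80 °C
Reagents that add atoms: bis(pinacolato)diboron, CC1(C)OB(OC1(C)C)B1OC(C)(C)C(C)(C)O1
Why: Miyaura borylation of β-keto-ester-derived alkenyl triflates proceeds by oxidative addition to zerovalent palladium, transmetalation and reductive elimination, all with retention of alkene geometry, and the mild carbonate base limits Suzuki coupling of the product with unreacted triflate (the descriptor changes from Z to E only because boron ranks below carbon).

Step 6
Reactants: 2 2-phenylethyl N,N-diisopropylcarbamate; 10 tert-butyl (E)-2-benzyl-4-phenyl-3-(4,4,5,5-tetramethyl-1,3,2-dioxaborolan-2-yl)but-2-enoate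
Product: 13 tert-butyl (2Z,4S)-2,3-dibenzyl-5-phenyl-4-(4,4,5,5-tetramethyl-1,3,2-dioxaborolan-2-yl)pent-2-enoate, via lithiated carbamate 11 (not isolated), via lithium boronate complex 12 (not isolated)
Conditions: 2 (1.1 equiv), (+)-sparteine (1.1 equiv), s-BuLi (1.0 equiv), Et2O, −78 °C, 5 h; then 10 (1.1 equiv) in Et2O, −78 °C, 1 h; then MgBr2·OEt2, −78 °C → reflux
Reagents that add atoms: none
Why: s-BuLi/(+)-sparteine removes the pro-R hydrogen next to oxygen to give the configurationally stable lithiated carbamate 11, which adds to boron of 10 with retention to form boronate complex 12; on warming with the Lewis acid, alkenyl carbon C4 migrates from boron to C5 antiperiplanar to the departing carbamate, with inversion at C5 and retention of alkene geometry (1,2-metallate rearrangement). The closest known reaction type is the lithiation–borylation of alkenyl pinacol boronates with sparteine-ligated lithiated primary carbamates, which gives enantioenriched allylic boronates. No ring is closed; the step forms the C4–C5 bond through the temporary C5–B bond. The one new stereocentre (C5, S) is controlled by the diamine alone, because the deprotonation is enantiotopos-selective and both borylation and migration are stereospecific. The step needs attack at boron in preference to the ester carbonyl and to the acidic benzylic C–H bonds of 10; the Lewis acidity of boron, the bulk of the tert-butyl ester, the low temperature and the slight excess of 10 over the organolithium are relied on for this. The cis relationship of C5 and the ester needed for lactonisation is already fixed in 10.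

Step 7
Reactants: 13 tert-butyl (2Z,4S)-2,3-dibenzyl-5-phenyl-4-(4,4,5,5-tetramethyl-1,3,2-dioxaborolan-2-yl)pent-2-enoate (crude, used at once)
Product: 14 tert-butyl (2Z,4S)-2,3-dibenzyl-4-hydroxy-5-phenylpent-2-enoate
Conditions: NaBO3·4H2O, THF/H2O, 0 °C → rt
Reagents that add atoms: sodium perborate (peroxoborate form), [Na+].OO[B-](O)(O)O
Why: In this boronate oxidation the peroxide adds to boron and C5 migrates from boron to oxygen with retention, so the S alcohol is expected, and the mild perborate medium at low temperature is chosen to spare the enoate and the acidic C5–H and to outrun any 1,3-shift of boron.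

Step 8
Reactants: 14 tert-butyl (2Z,4S)-2,3-dibenzyl-4-hydroxy-5-phenylpent-2-enoate
Product: 15 maculalactone A, (5S)-3,4,5-tribenzylfuran-2(5H)-one
Conditions: TFA, CH2Cl2, 0 °C → rt
Reagents that add atoms: none
Why: Acidolysis of the tert-butyl ester (loss of 2-methylpropene) and acid-catalysed lactonisation of the Z-γ-hydroxy acid (5-exo-trig acyl substitution) close the butenolide without breaking the C5–O bond or enolising the product, so the S configuration is kept.

**Compound list**

1 | 2-phenylethanol | OCCc1ccccc1 | starting material
2 | 2-phenylethyl N,N-diisopropylcarbamate | CC(C)N(C(C)C)C(=O)OCCc1ccccc1 | intermediate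
3 | phenylacetyl chloride | O=C(Cl)Cc1ccccc1 | starting material
4 | Meldrum's acid (2,2-dimethyl-1,3-dioxane-4,6-dione) | CC1(C)OC(=O)CC(=O)O1 | starting material
5 | phenylacetyl Meldrum's acid (enol form, 5-(1-hydroxy-2-phenylethylidene)-2,2-dimethyl-1,3-dioxane-4,6-dione) | CC1(C)OC(=O)C(=C(O)Cc2ccccc2)C(=O)O1 | intermediate
6 | tert-butyl 3-oxo-4-phenylbutanoate | CC(C)(C)OC(=O)CC(=O)Cc1ccccc1 | intermediate
7 | benzyl bromide | BrCc1ccccc1 | starting material
8 | tert-butyl 2-benzyl-3-oxo-4-phenylbutanoate (racemic) | CC(C)(C)OC(=O)C(Cc1ccccc1)C(=O)Cc1ccccc1 | intermediate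
9 | tert-butyl (Z)-2-benzyl-4-phenyl-3-{[(trifluoromethyl)sulfonyl]oxy}but-2-enoate | CC(C)(C)OC(=O)/C(Cc1ccccc1)=C(/Cc1ccccc1)OS(=O)(=O)C(F)(F)F | intermediate
10 | tert-butyl (E)-2-benzyl-4-phenyl-3-(4,4,5,5-tetramethyl-1,3,2-dioxaborolan-2-yl)but-2-enoate | CC(C)(C)OC(=O)/C(Cc1ccccc1)=C(/Cc1ccccc1)B1OC(C)(C)C(C)(C)O1 | intermediate
11 | (R)-1-lithio-2-phenylethyl N,N-diisopropylcarbamate, (+)-sparteine complex | CC(C)N(C(C)C)C(=O)O[C@H]([Li])Cc1ccccc1 | intermediate
12 | lithium boronate complex of 11 and 10 (boron bound to C5 with retention) | [Li+].CC(C)N(C(C)C)C(=O)O[C@@H](Cc1ccccc1)[B-]1(OC(C)(C)C(C)(C)O1)/C(Cc1ccccc1)=C(/Cc1ccccc1)C(=O)OC(C)(C)C | intermediate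
13 | tert-butyl (2Z,4S)-2,3-dibenzyl-5-phenyl-4-(4,4,5,5-tetramethyl-1,3,2-dioxaborolan-2-yl)pent-2-enoate | CC(C)(C)OC(=O)/C(Cc1ccccc1)=C(/Cc1ccccc1)[C@H](Cc1ccccc1)B1OC(C)(C)C(C)(C)O1 | intermediate
14 | tert-butyl (2Z,4S)-2,3-dibenzyl-4-hydroxy-5-phenylpent-2-enoate | CC(C)(C)OC(=O)/C(Cc1ccccc1)=C(/Cc1ccccc1)[C@H](Cc1ccccc1)O | intermediate
15 | maculalactone A, (5S)-3,4,5-tribenzylfuran-2(5H)-one | O=C1O[C@@H](Cc2ccccc2)C(Cc2ccccc2)=C1Cc1ccccc1 | target

**Step count**

Total: 8 steps. Longest linear sequence: 7 steps (steps 2 to 8, from phenylacetyl chloride and Meldrum's acid); step 1 is a one-step side branch.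

**Steps most likely to fail**

Step 6. The boronate complex may form slowly or reversibly at the hindered, ester-flanked boron of 10, and the electron-poor alkenyl group may migrate sluggishly. The organolithium may instead remove a benzylic proton of 10 or of 2 (with loss of carbamate) or add to the ester. The fallback builds C4–C5 and the C5 stereocentre separately by known chemistry. It sets out from triflate 9: carbonylative Stille coupling with benzyltributylstannane (Pd(PPh3)4, LiCl, CO 1 atm, THF, 55 °C) should give tert-butyl (Z)-2,3-dibenzyl-4-oxo-5-phenylpent-2-enoate F1. Corey–Bakshi–Shibata reduction of F1 ((R)-2-methyl-CBS-oxazaborolidine, catecholborane, toluene, −78 °C) follows; with the tetrasubstituted alkenyl group acting as the large substituent, the R catalyst is predicted to deliver the S alcohol. This returns to the route at 14.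

Step 4. Chelation control in the O-sulfonylation may be incomplete, and the resulting loss of geometric purity would carry through step 5 and place boron trans to the ester. The fallback fixes the geometry by syn addition to an alkyne. It sets out from benzyl bromide 7 and commercial 3-phenyl-1-propyne (C#CCc1ccccc1): EtMgBr, THF, then CuBr (cat.) and 7 should give 1,4-diphenylbut-2-yne F2. Copper-catalysed boracarboxylation (bis(pinacolato)diboron, CO2 1 atm, LiOtBu kept near one equivalent to limit propargyl–allenyl isomerisation, chloro(1,3-dimesitylimidazolin-2-ylidene)copper cat., THF, 80 °C) adds boron and carboxylate syn across the symmetrical triple bond to give the lithium boralactonate F3. Cold dilute HCl releases (E)-2-benzyl-4-phenyl-3-(4,4,5,5-tetramethyl-1,3,2-dioxaborolan-2-yl)but-2-enoic acid F4, and tert-butyl 2,2,2-trichloroacetimidate (cyclohexane/CH2Cl2, rt) esterifies it. This rejoins the route at 10 and bypasses steps 2 to 5.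

Step 7. In the aqueous, mildly basic medium the C5 alkoxide may close onto the ester, and the lactone so formed may lose its C5 proton, eroding configuration; slow oxidation would also leave time for a 1,3-shift of boron. The fallback transfers oxygen under anhydrous neutral conditions and goes straight to the lactone. It sets out from 13: trimethylamine N-oxide (anhydrous, THF, 0 °C → rt) should give the borate ester tert-butyl (2Z,4S)-2,3-dibenzyl-5-phenyl-4-[(4,4,5,5-tetramethyl-1,3,2-dioxaborolan-2-yl)oxy]pent-2-enoate F5. TFA/CH2Cl2 then converts F5 directly into the lactone, with no free alkoxide or hydroxide at any stage. This rejoins the route at 15 and skips 14.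

**Further compounds**

F1 | step 6 | tert-butyl (Z)-2,3-dibenzyl-4-oxo-5-phenylpent-2-enoate | CC(C)(C)OC(=O)/C(Cc1ccccc1)=C(/Cc1ccccc1)C(=O)Cc1ccccc1
F2 | step 4 | 1,4-diphenylbut-2-yne | C(C#CCc1ccccc1)c1ccccc1
F3 | step 4 | lithium boralactonate (lithium 3,4-dibenzyl-5-oxo-2,5-dihydro-1,2-oxaborol-2-uide, spiro pinacolate at boron) | [Li+].O=C1O[B-]2(OC(C)(C)C(C)(C)O2)C(Cc3ccccc3)=C1Cc1ccccc1
F4 | step 4 | (E)-2-benzyl-4-phenyl-3-(4,4,5,5-tetramethyl-1,3,2-dioxaborolan-2-yl)but-2-enoic acid | OC(=O)/C(Cc1ccccc1)=C(/Cc1ccccc1)B1OC(C)(C)C(C)(C)O1
F5 | step 7 | tert-butyl (2Z,4S)-2,3-dibenzyl-5-phenyl-4-[(4,4,5,5-tetramethyl-1,3,2-dioxaborolan-2-yl)oxy]pent-2-enoate | CC(C)(C)OC(=O)/C(Cc1ccccc1)=C(/Cc1ccccc1)[C@H](Cc1ccccc1)OB1OC(C)(C)C(C)(C)O1
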